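**Plan**

- Retrosynthesis: the two silyl ethers come off last. The pyran ring is then cut at C3–C4 and O1–C2, giving an A-ring ortho-quinone methide (O1=C8a–C4a=C4) and a B-ring 2-hydroxystyrene (C2=C3).
- Enabling feature: the ring O1–C2–C3–C4–C4a–C8a is the formal [4+2] adduct of that methide and the vinyl group. The 2'-hydroxyl beside C2 is the hydrogen-bond handle for a chiral acid and the donor that makes the styrene nucleophilic.
- The side chain is cut at C8–C1'' (aromatic Claisen) and C2''=C3'' (cross-metathesis).
- Forward: methyl 4-methoxysalicylate is elaborated in six steps (O-allylation, Claisen, metathesis with methacrolein, Luche reduction, silylation, ester reduction) to the salicyl alcohol. The styrene is made in two steps from 2,4-dihydroxybenzaldehyde. The cycloaddition closes the only new ring, and one desilylation finishes.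
- Stereochemistry: C2 (S) is set in the key step by a chiral phosphoric acid. The E-alkene comes from the metathesis with methacrolein and is not touched afterwards.

Key step: step 9

Assumption: the sense of induction of the phosphoric acid cannot be predicted with certainty for this substrate. The (R)-catalyst is written; its mirror image would be used if a test adduct proves to be 2R.

Remark: the salicylate ester is used instead of the salicylaldehyde so that the benzylic and the allylic oxygen stay at different oxidation levels until the allylic one is silylated.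

**Route**

Step 1
Reactants: 1 methyl 2-hydroxy-4-methoxybenzoate; 2 allyl bromide
Product: 3 methyl 4-methoxy-2-(prop-2-en-1-yloxy)benzoate
Conditions: K2CO3, DMF, 60 °C
Reagents that add atoms: none
Why: Williamson etherification of the salicylate phenol with a reactive allylic bromide; carbonate leaves the methyl ester untouched.

Step 2
Reactants: 3 methyl 4-methoxy-2-(prop-2-en-1-yloxy)benzoate
Product: 4 methyl 2-hydroxy-4-methoxy-3-(prop-2-en-1-yl)benzoate
Conditions: N,N-diethylaniline, 200 °C
Reagents that add atoms: none
Why: Aromatic Claisen rearrangement; the [3,3] shift can only go to C3 because the other ortho position carries the ester, so the allyl group lands between the phenol and the methoxy group.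

Step 3
Reactants: 4 methyl 2-hydroxy-4-methoxy-3-(prop-2-en-1-yl)benzoate; 5 methacrolein
Product: 6 methyl 2-hydroxy-4-methoxy-3-[(2E)-3-methyl-4-oxobut-2-en-1-yl]benzoate
Conditions: Hoveyda–Grubbs II (5 mol %), methacrolein (10 equiv), CH2Cl2, 40 °C
Reagents that add atoms: none
Why: Olefin cross-metathesis of a terminal alkene with methacrolein, which does not homodimerise, should give the trisubstituted enal with the favoured E geometry (aryl-CH2 trans to CHO); the ester-chelated phenol is a spectator.

Step 4
Reactants: 6 methyl 2-hydroxy-4-methoxy-3-[(2E)-3-methyl-4-oxobut-2-en-1-yl]benzoate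
Product: 7 methyl 2-hydroxy-3-[(2E)-4-hydroxy-3-methylbut-2-en-1-yl]-4-methoxybenzoate
Conditions: NaBH4, CeCl3·7H2O, MeOH, 0 °C
Reagents that add atoms: none
Why: Luche 1,2-reduction should reduce the enal carbonyl without conjugate reduction and leave the salicylate ester and the E-alkene intact.

Step 5
Reactants: 7 methyl 2-hydroxy-3-[(2E)-4-hydroxy-3-methylbut-2-en-1-yl]-4-methoxybenzoate
Product: 8 methyl 3-[(2E)-4-(tert-butyldimethylsilyloxy)-3-methylbut-2-en-1-yl]-2-hydroxy-4-methoxybenzoate
Conditions: TBSCl (1.05 equiv), imidazole, CH2Cl2, 0 °C
Reagents that add atoms: tert-butyldimethylsilyl chloride, CC(C)(C)[Si](C)(C)Cl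
Why: Silyl ether formation with one equivalent of chloride should take the unhindered primary allylic hydroxyl, since the phenol is hydrogen-bonded to the ester carbonyl and flanked by two ortho substituents.

Step 6
Reactants: 8 methyl 3-[(2E)-4-(tert-butyldimethylsilyloxy)-3-methylbut-2-en-1-yl]-2-hydroxy-4-methoxybenzoate
Product: 9 2-[(2E)-4-(tert-butyldimethylsilyloxy)-3-methylbut-2-en-1-yl]-6-(hydroxymethyl)-3-methoxyphenol
Conditions: LiAlH4, THF, 0 °C; Rochelle salt work-up
Reagents that add atoms: none
Why: Hydride reduction of a salicylate ester to the salicyl alcohol is standard; the allylic silyl ether and the isolated alkene are inert at 0 °C, and the neutral tartrate work-up avoids premature ionisation of the activated benzylic alcohol.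

Step 7
Reactants: 10 2,4-dihydroxybenzaldehyde
Product: 11 4-(tert-butyldimethylsilyloxy)-2-hydroxybenzaldehyde
Conditions: TBSCl (1.05 equiv), imidazole, CH2Cl2, 0 °C
Reagents that add atoms: tert-butyldimethylsilyl chloride, CC(C)(C)[Si](C)(C)Cl
Why: Regioselective silylation; the 2-hydroxyl is locked in a hydrogen bond to the aldehyde, so the 4-hydroxyl should react first.

Step 8
Reactants: 11 4-(tert-butyldimethylsilyloxy)-2-hydroxybenzaldehyde
Product: 12 5-(tert-butyldimethylsilyloxy)-2-vinylphenol
Conditions: Ph3PCH3Br (2.6 equiv), n-BuLi (2.5 equiv), THF, 0 °C; then 11, 0 °C to rt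
Reagents that add atoms: methyltriphenylphosphonium bromide, C[P+](c1ccccc1)(c1ccccc1)c1ccccc1.[Br-]
Why: Wittig methylenation as routinely used for salicylaldehydes; one equivalent of ylide is consumed by the phenol and the second converts the aldehyde into the vinyl group.

Step 9
Reactants: 9 2-[(2E)-4-(tert-butyldimethylsilyloxy)-3-methylbut-2-en-1-yl]-6-(hydroxymethyl)-3-methoxyphenol; 12 5-(tert-butyldimethylsilyloxy)-2-vinylphenol
Product: 15 (2S)-8-[(2E)-4-(tert-butyldimethylsilyloxy)-3-methylbut-2-en-1-yl]-2-[4-(tert-butyldimethylsilyloxy)-2-hydroxyphenyl]-7-methoxychromane, via A-ring ortho-quinone methide 13 (not isolated), via ring-open B-ring quinone methide 14 (not isolated)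
Conditions: (R)-TRIP (10 mol %), 4 Å MS, PhMe, 0 °C, slow addition of 9 to 12 (1.5 equiv); Et3N quench
Reagents that add atoms: none
Why: Proposed new method: the phosphoric acid protonates the benzylic hydroxyl of 9, whose ionisation is eased by the para-methoxy and ortho-hydroxy groups, and loss of water gives the terminus-unsubstituted methide 13, hydrogen-bonded to the phosphate that also binds the 2-hydroxyl of 12. The terminal vinyl carbon of 12 adds to the methide carbon (C3–C4) to give 14, a B-ring ortho-quinone methide, and the A-ring phenol then adds to its exocyclic carbon in a 6-exo-trig oxa-Michael closure (O1–C2), so the pyran ring arises by a stepwise inverse-demand oxa-[4+2] annulation. The closest known reaction type is the chiral phosphoric acid-catalysed oxa-[4+2] cycloaddition of aryl-substituted ortho-quinone methides from ortho-hydroxybenzhydrols with ortho-hydroxystyrenes, together with phosphoric acid-catalysed conjugate additions of oxygen nucleophiles to ortho-quinone methides; new here is the unsubstituted methide terminus, which makes C2 the only stereocentre and leaves it to be set in the C–O bond formation alone. The C2 configuration should be controlled by the catalyst, which holds the carbonyl oxygen of 14 (the former 2'-hydroxyl) and the attacking phenol in its chiral pocket and so exposes one face of the exocyclic alkene. Regioselectivity (aryl at C2) follows from the electrophilic methide carbon meeting the styrene terminus made nucleophilic by the 2-hydroxy and 4-silyloxy donors, and the side-chain alkene should stay inert because a trisubstituted alkene bearing an allylic oxygen is not protonated by so weak an acid. Slow addition of 9 at 0 °C keeps the methide concentration low against self-condensation, and the amine quench limits acid-mediated reopening of the labile C2–O1 bond.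

Step 10
Reactants: 15 (2S)-8-[(2E)-4-(tert-butyldimethylsilyloxy)-3-methylbut-2-en-1-yl]-2-[4-(tert-butyldimethylsilyloxy)-2-hydroxyphenyl]-7-methoxychromane
Product: 16 morusyunnansin E, 4-[(2S)-8-[(2E)-4-hydroxy-3-methylbut-2-en-1-yl]-7-methoxychroman-2-yl]benzene-1,3-diol
Conditions: TBAF (3 equiv), AcOH (3 equiv), THF, 0 °C to rt
Reagents that add atoms: none
Why: Fluoride cleavage of the aryl and the primary allylic silyl ethers; the acetic acid buffer keeps the 2'- and 4'-phenols protonated, so no phenoxide-driven opening of the C2–O1 bond should scramble the stereocentre, and the alkene and methyl ether are unaffected.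

**Compound list**

1 | methyl 2-hydroxy-4-methoxybenzoate | COC(=O)c1ccc(OC)cc1O | starting material
2 | allyl bromide | C=CCBr | starting material
3 | methyl 4-methoxy-2-(prop-2-en-1-yloxy)benzoate | COC(=O)c1ccc(OC)cc1OCC=C | intermediate
4 | methyl 2-hydroxy-4-methoxy-3-(prop-2-en-1-yl)benzoate | COC(=O)c1ccc(OC)c(CC=C)c1O | intermediate
5 | methacrolein | CC(=C)C=O | starting material
6 | methyl 2-hydroxy-4-methoxy-3-[(2E)-3-methyl-4-oxobut-2-en-1-yl]benzoate | COC(=O)c1ccc(OC)c(C/C=C(\C)C=O)c1O | intermediate
7 | methyl 2-hydroxy-3-[(2E)-4-hydroxy-3-methylbut-2-en-1-yl]-4-methoxybenzoate | COC(=O)c1ccc(OC)c(C/C=C(\C)CO)c1O | intermediate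
8 | methyl 3-[(2E)-4-(tert-butyldimethylsilyloxy)-3-methylbut-2-en-1-yl]-2-hydroxy-4-methoxybenzoate | COC(=O)c1ccc(OC)c(C/C=C(\C)CO[Si](C)(C)C(C)(C)C)c1O | intermediate
9 | 2-[(2E)-4-(tert-butyldimethylsilyloxy)-3-methylbut-2-en-1-yl]-6-(hydroxymethyl)-3-methoxyphenol | COc1ccc(CO)c(O)c1C/C=C(\C)CO[Si](C)(C)C(C)(C)C | intermediate
10 | 2,4-dihydroxybenzaldehyde | O=Cc1ccc(O)cc1O | starting material
11 | 4-(tert-butyldimethylsilyloxy)-2-hydroxybenzaldehyde | O=Cc1ccc(O[Si](C)(C)C(C)(C)C)cc1O | intermediate
12 | 5-(tert-butyldimethylsilyloxy)-2-vinylphenol | C=Cc1ccc(O[Si](C)(C)C(C)(C)C)cc1O | intermediate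
13 | A-ring ortho-quinone methide, 2-[(2E)-4-(tert-butyldimethylsilyloxy)-3-methylbut-2-en-1-yl]-3-methoxy-6-methylidenecyclohexa-2,4-dien-1-one (not isolated) | C=C1C=CC(OC)=C(C/C=C(\C)CO[Si](C)(C)C(C)(C)C)C1=O | intermediate
14 | ring-open adduct, 6-{3-[3-((2E)-4-(tert-butyldimethylsilyloxy)-3-methylbut-2-en-1-yl)-2-hydroxy-4-methoxyphenyl]propylidene}-3-(tert-butyldimethylsilyloxy)cyclohexa-2,4-dien-1-one (not isolated) | COc1ccc(CCC=C2C=CC(O[Si](C)(C)C(C)(C)C)=CC2=O)c(O)c1C/C=C(\C)CO[Si](C)(C)C(C)(C)C | intermediate
15 | (2S)-8-[(2E)-4-(tert-butyldimethylsilyloxy)-3-methylbut-2-en-1-yl]-2-[4-(tert-butyldimethylsilyloxy)-2-hydroxyphenyl]-7-methoxychromane | COc1ccc2c(c1C/C=C(\C)CO[Si](C)(C)C(C)(C)C)O[C@H](c1ccc(O[Si](C)(C)C(C)(C)C)cc1O)CC2 | intermediate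
16 | morusyunnansin E | COc1ccc2c(c1C/C=C(\C)CO)O[C@H](c1ccc(O)cc1O)CC2 | target

**Count and risks**

Total step count: 10. Longest linear sequence: 8 steps (steps 1–6, 9, 10).

Steps most likely to fail:

1. Step 9. The ring closure may show poor facial discrimination, because the catalyst has to control a C–O bond formation with no stereocentre at C4 to help it. The ee may also erode by acid-reversible ionisation of the C2–O1 bond, and acid-induced self-reaction of the electron-rich styrene or of the methide may compete. Fallback, from 9 and 12: the two are heated without acid (xylene, 140 °C, BHT). This is the established thermal loss of water from a 2-hydroxybenzyl alcohol with capture of the quinone methide by a styrene. It should give the racemic bis-silyl flavan F1, which is resolved by preparative chiral SFC on a polysaccharide phase. The 2S enantiomer is compound 15, where the route is rejoined.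

2. Step 3. The metathesis may stall with the volatile, electron-poor 1,1-disubstituted partner, and ruthenium hydrides may move the allyl double bond into conjugation with the arene. Fallback, from 4: cross-metathesis in neat 2-methyl-2-butene (Grubbs II, rt), a fast and well-behaved prenyl synthesis, should give methyl 2-hydroxy-4-methoxy-3-(3-methylbut-2-en-1-yl)benzoate F2. Selenium dioxide (catalytic) with tert-butyl hydroperoxide in CH2Cl2 then oxidises the E-methyl group, as is usual for prenyl groups, and the route is rejoined at allylic alcohol 7. Any enal 6 formed by over-oxidation is returned to 7 under the conditions of step 4.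

3. Step 8. The aryl silyl ether may be lost under the strongly basic ylide conditions in the presence of a phenoxide, and the electron-rich vinylphenol may polymerise during the long chromatography needed to remove the phosphine oxide. Fallback, from 11: Peterson olefination. (Trimethylsilyl)methylmagnesium chloride (2.5 equiv, THF, 0 °C) should add to the aldehyde to give the β-hydroxysilane 5-(tert-butyldimethylsilyloxy)-2-[1-hydroxy-2-(trimethylsilyl)ethyl]phenol F3. Brief exposure to catalytic PPTS in CH2Cl2 at 0 °C then eliminates the silanol, helped by the ortho-hydroxy, para-silyloxy and β-silyl groups, with only a volatile by-product. The route is rejoined at styrene 12.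

**Further compounds**

F1 | step 9 | racemic 8-[(2E)-4-(tert-butyldimethylsilyloxy)-3-methylbut-2-en-1-yl]-2-[4-(tert-butyldimethylsilyloxy)-2-hydroxyphenyl]-7-methoxychromane | COc1ccc2c(c1C/C=C(\C)CO[Si](C)(C)C(C)(C)C)OC(c1ccc(O[Si](C)(C)C(C)(C)C)cc1O)CC2
F2 | step 3 | methyl 2-hydroxy-4-methoxy-3-(3-methylbut-2-en-1-yl)benzoate | COC(=O)c1ccc(OC)c(CC=C(C)C)c1O
F3 | step 8 | 5-(tert-butyldimethylsilyloxy)-2-[1-hydroxy-2-(trimethylsilyl)ethyl]phenol (racemic) | C[Si](C)(C)CC(O)c1ccc(O[Si](C)(C)C(C)(C)C)cc1O
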